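The flavan C ring (O1, C2, C3, C4, C4a, C8a) is first built one atom short, as a 2-aryl-2,3-dihydrobenzofuran-3-ol in which C4 hangs on the carbinol carbon C3 as an exocyclic CH2OH. Sulfonylation of that primary hydroxyl releases a semipinacol 1,2-shift of ring A: C4a, which has the oxygens of C5, C7 and C8a ortho and para to it, moves from C3 to C4. One operation thus enlarges the furan to the pyran ring, forms C4–C4a and turns C3 into a ketone, while C2 stays intact. Hydride attack anti to the C2 aryl then gives the cis 3-ol; the apigenin unit is joined to C6 last by Negishi coupling.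

Key step: step 6

Assumption: the axis between flavone C3 and flavan C6 carries no descriptor in the target and is treated as a set of interconverting rotamers, so no step controls it.
Assumption: the sense of induction in step 3 is taken from simple 1-arylpropargyl esters. Should it be the opposite, the antipodal pybox ligand is used.

Step 1
Reactants: 1 4-(benzyloxy)benzaldehyde; 2 ethynylmagnesium bromide
Product: 4 rac-1-[4-(benzyloxy)phenyl]prop-2-yn-1-yl acetate, via bromomagnesium alkoxide 3 (not isolated)
Conditions: HC≡CMgBr, THF, 0 °C; then Ac2O, 0 °C to rt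
Reagents that add atoms: acetic anhydride CC(=O)OC(C)=O
Why: Grignard 1,2-addition of the acetylide to the aldehyde followed by O-acylation of the alkoxide in the same flask; the new centre is left racemic on purpose because step 3 passes through a planar intermediate.

Step 2
Reactants: 5 3,5-bis(benzyloxy)phenol
Product: 6 3,5-bis(benzyloxy)-2-iodophenol
Conditions: NIS (1.0 equiv), CH2Cl2, −20 to 0 °C
Reagents that add atoms: N-iodosuccinimide O=C1CCC(=O)N1I
Why: Electrophilic aromatic iodination of the activated phenol should go to one of the two equivalent positions ortho to the small free hydroxyl, since the para position is walled in by two benzyloxy groups, and one equivalent of reagent at low temperature limits it to one iodine.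

Step 3
Reactants: 4 rac-1-[4-(benzyloxy)phenyl]prop-2-yn-1-yl acetate; 6 3,5-bis(benzyloxy)-2-iodophenol
Product: 7 (S)-1,5-bis(benzyloxy)-3-{1-[4-(benzyloxy)phenyl]prop-2-yn-1-yloxy}-2-iodobenzene
Conditions: CuOTf·0.5C6H6 (5 mol %), (R,R)-Ph-pybox (10 mol %), i-Pr2NEt, THF, −20 °C
Reagents that add atoms: none
Why: Copper-catalysed enantioselective propargylic etherification: the monovalent copper acetylide of 4 loses acetate to give a planar copper allenylidene on which both enantiomers of 4 converge, and the phenoxide oxygen of 6 attacks the gamma carbon inside the chiral pybox pocket, which sets the later C2 (S in 7, the same spatial arrangement as 2R in the target).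

Step 4
Reactants: 7 (S)-aryl propargyl ether
Product: 8 (2R)-4,6-bis(benzyloxy)-2-[4-(benzyloxy)phenyl]-3-methylidene-2,3-dihydro-1-benzofuran
Conditions: Bu3SnH, Et3B (cat.), air, toluene, 0 °C; filtration through basic alumina, used without delay
Reagents that add atoms: none
Why: Tin hydride radical chain: iodine abstraction gives the aryl radical, which closes the five-membered ring by a fast 5-exo-dig attack on the alkyne, and the vinyl radical takes hydrogen from the stannane, all in a neutral medium that leaves C2 and the acid-sensitive exocyclic double bond alone.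

Step 5
Reactants: 8 (2R)-3-methylidene-dihydrobenzofuran
Product: 9 (2R,3R)-4,6-bis(benzyloxy)-2-[4-(benzyloxy)phenyl]-3-(hydroxymethyl)-2,3-dihydro-1-benzofuran-3-ol
Conditions: OsO4 (2 mol %), NMO, pyridine, acetone–H2O, 0 °C to rt
Reagents that add atoms: N-methylmorpholine N-oxide C[N+]1([O-])CCOCC1; water O
Why: Upjohn syn-dihydroxylation picks the only alkene, an electron-rich 1,1-disubstituted one; osmium should add anti to the C2 aryl group and so place the 3-hydroxyl trans to it, but this centre is erased in step 6 and its configuration is of no consequence.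

Step 6
Reactants: 9 (2R,3R)-diol
Product: 11 (2R)-5,7-bis(benzyloxy)-2-[4-(benzyloxy)phenyl]chroman-3-one, via primary triflate 10 (not isolated)
Conditions: Tf2O (1.05 equiv), 2,6-di-tert-butyl-4-methylpyridine, CH2Cl2, −78 to −30 °C; aq NaHCO3
Reagents that add atoms: trifluoromethanesulfonic anhydride O=S(=O)(OS(=O)(=O)C(F)(F)F)C(F)(F)F (its atoms end in 10 only)
Why: The less hindered primary hydroxyl is sulfonylated selectively, and triflate 10 ionises only with anchimeric help: ring A carbon C3a (the later C4a), which has oxygen donors on both ortho positions and on the para position, bridges to the CH2 carbon anti to the leaving group while the lone pair of the C3 hydroxyl pushes, so that the C3–C3a bond is exchanged for the C4–C4a bond and C3 becomes the carbonyl group. The closest known reaction type is the semipinacol rearrangement of a 1,2-diol monosulfonate, the Tiffeneau–Demjanov-type one-carbon enlargement by which derivatives of benzo-fused cyclic ketones are turned into their ring-enlarged beta-ketones through aryl migration. No ring is closed from an open chain: the dihydrofuran ring is enlarged by a suprafacial 1,2-shift through a three-membered, phenonium-like bridge (3-exo-tet attack of C3a on CH2), which leaves the six-membered ring O1–C2–C3–C4–C4a–C8a. No stereocentre is created; the carbinol centre C3 is erased, so both C3 epimers of 9 converge, and C2 is not touched because the medium holds only a hindered pyridine at low temperature. The step needs aryl migration to beat migration of C2 (which would give the flavanone), oxirane closure and loss of water to the benzofuran; the first is secured by the donor pattern of ring A against the electron-poor, oxygen-bearing C2, the others by the absence of free acid or alkoxide base and by the very good leaving group.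

Step 7
Reactants: 11 (2R)-flavan-3-one
Product: 12 (2R,3R)-5,7-bis(benzyloxy)-2-[4-(benzyloxy)phenyl]chroman-3-ol
Conditions: LiBH(s-Bu)3, LiBr, THF, −78 °C; H2O
Reagents that add atoms: none
Why: Substrate-controlled ketone reduction: the bulky borohydride attacks the half-chair ketone from the face opposite the pseudo-equatorial C2 aryl group, which sets C3 as R with the hydroxyl cis to the aryl, and the low temperature keeps the enolisable C2 from epimerising.

Step 8
Reactants: 12 (2R,3R)-tri-O-benzyl flavan-3-ol
Product: 14 (2R,3R)-5,7-bis(benzyloxy)-2-[4-(benzyloxy)phenyl]-8-bromo-6-iodochroman-3-ol, via 8-bromide 13 (not isolated)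
Conditions: NBS (1.0 equiv), CH2Cl2, −78 to 0 °C; then NIS (1.1 equiv), CF3CO2H (10 mol %), 0 °C to rt
Reagents that add atoms: N-bromosuccinimide O=C1CCC(=O)N1Br; N-iodosuccinimide O=C1CCC(=O)N1I
Why: Two successive electrophilic aromatic halogenations: in 5,7-dibenzylated flavan-3-ols C8 is the more nucleophilic and less crowded site, so bromine blocks it first, after which iodine can only enter C6 between the two benzyloxy groups.

Step 9
Reactants: 15 apigenin
Product: 16 5,7-bis(benzyloxy)-2-[4-(benzyloxy)phenyl]-4H-chromen-4-one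
Conditions: BnBr (excess), K2CO3, DMF, 80 °C
Reagents that add atoms: benzyl bromide BrCc1ccccc1
Why: Williamson ether synthesis on all three phenols, with heat and excess reagent to bring in the hydrogen-bonded 5-hydroxyl as well.

Step 10
Reactants: 16 tri-O-benzylapigenin; 14 (2R,3R)-8-bromo-6-iodo flavan-3-ol
Product: 18 5,7-bis(benzyloxy)-2-[4-(benzyloxy)phenyl]-3-{(2R,3R)-5,7-bis(benzyloxy)-2-[4-(benzyloxy)phenyl]-8-bromo-3-hydroxychroman-6-yl}-4H-chromen-4-one, via flavon-3-ylzinc chloride 17 (not isolated)
Conditions: TMPZnCl·LiCl, THF, 25 °C; then 14 (limiting), Pd(OAc)2 (5 mol %), SPhos (10 mol %), THF, 50 °C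
Reagents that add atoms: TMPZnCl·LiCl CC1(C)CCCC(C)(C)N1[Zn]Cl.[Li+].[Cl-] (zinc and chlorine end in 17 only)
Why: Amide-base zincation of the only acidic chromone position (C3–H) followed by Negishi cross-coupling, in which zerovalent palladium inserts into C–I before C–Br, the bulky biaryl phosphine supports the crowded biaryl bond, and the mild arylzinc used in excess tolerates the free 3-hydroxyl.

Step 11
Reactants: 18 hexabenzyl 8-bromo biflavonoid
Product: 19 5,7-dihydroxy-2-(4-hydroxyphenyl)-3-[(2R,3R)-3,5,7-trihydroxy-2-(4-hydroxyphenyl)chroman-6-yl]-4H-chromen-4-one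
Conditions: H2 (1 atm), Pd(OH)2/C, Et3N (1.1 equiv), THF–MeOH, rt
Reagents that add atoms: none
Why: Heterogeneous hydrogenolysis cleaves the six benzyl ethers and the blocking C8–Br bond in one operation, while the tetrasubstituted chromone double bond, the cyclic C2–O1 bond and both stereocentres should not be touched at one atmosphere.

Compound list
1 | 4-(benzyloxy)benzaldehyde | O=Cc1ccc(OCc2ccccc2)cc1 | starting material
2 | ethynylmagnesium bromide | C#C[Mg]Br | starting material
3 | bromomagnesium 1-[4-(benzyloxy)phenyl]prop-2-yn-1-olate (racemic, not isolated) | C#CC(O[Mg]Br)c1ccc(OCc2ccccc2)cc1 | intermediate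
4 | rac-1-[4-(benzyloxy)phenyl]prop-2-yn-1-yl acetate | C#CC(OC(C)=O)c1ccc(OCc2ccccc2)cc1 | intermediate
5 | 3,5-bis(benzyloxy)phenol | Oc1cc(OCc2ccccc2)cc(OCc2ccccc2)c1 | starting material
6 | 3,5-bis(benzyloxy)-2-iodophenol | Oc1cc(OCc2ccccc2)cc(OCc2ccccc2)c1I | intermediate
7 | (S)-1,5-bis(benzyloxy)-3-{1-[4-(benzyloxy)phenyl]prop-2-yn-1-yloxy}-2-iodobenzene | C#C[C@H](Oc1cc(OCc2ccccc2)cc(OCc2ccccc2)c1I)c1ccc(OCc2ccccc2)cc1 | intermediate
8 | (2R)-4,6-bis(benzyloxy)-2-[4-(benzyloxy)phenyl]-3-methylidene-2,3-dihydro-1-benzofuran | C=C1[C@@H](c2ccc(OCc3ccccc3)cc2)Oc2cc(OCc3ccccc3)cc(OCc3ccccc3)c21 | intermediate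
9 | (2R,3R)-4,6-bis(benzyloxy)-2-[4-(benzyloxy)phenyl]-3-(hydroxymethyl)-2,3-dihydro-1-benzofuran-3-ol (3-OH trans to the 2-aryl group) | OC[C@@]1(O)[C@@H](c2ccc(OCc3ccccc3)cc2)Oc2cc(OCc3ccccc3)cc(OCc3ccccc3)c21 | intermediate
10 | primary triflate of 9 (not isolated) | O=S(=O)(OC[C@@]1(O)[C@@H](c2ccc(OCc3ccccc3)cc2)Oc2cc(OCc3ccccc3)cc(OCc3ccccc3)c21)C(F)(F)F | intermediate
11 | (2R)-5,7-bis(benzyloxy)-2-[4-(benzyloxy)phenyl]chroman-3-one | O=C1Cc2c(OCc3ccccc3)cc(OCc3ccccc3)cc2O[C@@H]1c1ccc(OCc2ccccc2)cc1 | intermediate
12 | (2R,3R)-5,7-bis(benzyloxy)-2-[4-(benzyloxy)phenyl]chroman-3-ol (2,3-cis, tri-O-benzyl-epiafzelechin) | O[C@@H]1Cc2c(OCc3ccccc3)cc(OCc3ccccc3)cc2O[C@@H]1c1ccc(OCc2ccccc2)cc1 | intermediate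
13 | (2R,3R)-5,7-bis(benzyloxy)-2-[4-(benzyloxy)phenyl]-8-bromochroman-3-ol (not isolated) | O[C@@H]1Cc2c(OCc3ccccc3)cc(OCc3ccccc3)c(Br)c2O[C@@H]1c1ccc(OCc2ccccc2)cc1 | intermediate
14 | (2R,3R)-5,7-bis(benzyloxy)-2-[4-(benzyloxy)phenyl]-8-bromo-6-iodochroman-3-ol | O[C@@H]1Cc2c(OCc3ccccc3)c(I)c(OCc3ccccc3)c(Br)c2O[C@@H]1c1ccc(OCc2ccccc2)cc1 | intermediate
15 | apigenin | O=c1cc(-c2ccc(O)cc2)oc2cc(O)cc(O)c12 | starting material
16 | 5,7-bis(benzyloxy)-2-[4-(benzyloxy)phenyl]-4H-chromen-4-one | O=c1cc(-c2ccc(OCc3ccccc3)cc2)oc2cc(OCc3ccccc3)cc(OCc3ccccc3)c12 | intermediate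
17 | {5,7-bis(benzyloxy)-2-[4-(benzyloxy)phenyl]-4-oxo-4H-chromen-3-yl}zinc chloride (not isolated) | O=c1c([Zn]Cl)c(-c2ccc(OCc3ccccc3)cc2)oc2cc(OCc3ccccc3)cc(OCc3ccccc3)c12 | intermediate
18 | hexabenzyl 8-bromo biflavonoid (name as in step 10) | O=c1c(-c2c(OCc3ccccc3)c(Br)c3c(c2OCc2ccccc2)C[C@@H](O)[C@@H](c2ccc(OCc4ccccc4)cc2)O3)c(-c2ccc(OCc3ccccc3)cc2)oc2cc(OCc3ccccc3)cc(OCc3ccccc3)c12 | intermediate
19 | 5,7-dihydroxy-2-(4-hydroxyphenyl)-3-[(2R,3R)-3,5,7-trihydroxy-2-(4-hydroxyphenyl)chroman-6-yl]-4H-chromen-4-one (CNP0222954.1) | O=c1c(-c2c(O)cc3c(c2O)C[C@@H](O)[C@@H](c2ccc(O)cc2)O3)c(-c2ccc(O)cc2)oc2cc(O)cc(O)c12 | target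

Total step count: 11. Longest linear sequence: 9 (steps 1, 3, 4, 5, 6, 7, 8, 10, 11; the line from 5 through step 2 is equally long).

Steps most likely to fail

Step 6. The tertiary carbinol next to the very electron-rich ring A may ionise and lose water across C2–C3, which aromatises the ring to a benzofuran. Alternatively the hydroxyl may close an oxirane on the primary sulfonate before ring A migrates. The fallback sets out from alkene 8 and never exposes a free carbinol. An oxidative rearrangement with trivalent iodine is used, PhI(OH)OTs in MeOH at −20 °C. It puts iodine on the terminal CH2 and methanol on C3, and iodobenzene then leaves with the same 1,2-shift of ring A, now pushed by the methoxy group. This gives the ketal (2R)-5,7-bis(benzyloxy)-2-[4-(benzyloxy)phenyl]-3,3-dimethoxychroman F1. Mild hydrolysis of F1 (oxalic acid on wet silica, CH2Cl2) comes back to the route at 11.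

Step 4. Hydrogen transfer to the aryl radical may occur before ring closure. The exocyclic double bond may also migrate into the ring during handling, which would erase C2. The fallback sets out from 7 and comes back at 8 by a polar, metal-catalysed closure instead of a radical chain. Under Pd(OAc)2, PPh3 and HCO2Na in DMF at 60 °C, the C–I bond adds oxidatively to zerovalent palladium. A syn 5-exo-dig carbopalladation of the alkyne follows, and formate delivers hydride to the vinylpalladium species. The crude alkene is then taken straight into step 5. This fallback makes no new compound (F0).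

Step 10. Coupling between two carbons that are each flanked on both sides may be sluggish. Protonation of the zinc reagent by the free hydroxyl, reduction of the iodide or insertion into the C–Br bond could then take over. The fallback reverses the polarity and sets out from 16 and 14.
- Treating 16 with LiN(i-Pr)2 in THF at −78 °C and then I2 gives 5,7-bis(benzyloxy)-2-[4-(benzyloxy)phenyl]-3-iodo-4H-chromen-4-one F2.
- Miyaura borylation of 14 (PdCl2(dppf), B2pin2, KOAc, dioxane, 80 °C) exchanges only the iodine. It gives (2R,3R)-5,7-bis(benzyloxy)-2-[4-(benzyloxy)phenyl]-8-bromo-6-(4,4,5,5-tetramethyl-1,3,2-dioxaborolan-2-yl)chroman-3-ol F3.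
- Suzuki–Miyaura coupling of F2 with F3 (Pd(OAc)2, SPhos, K3PO4, toluene–H2O, 60 °C) comes back to the route at 18.

Further compounds
F1 | step 6 | (2R)-5,7-bis(benzyloxy)-2-[4-(benzyloxy)phenyl]-3,3-dimethoxychroman | COC1(OC)Cc2c(OCc3ccccc3)cc(OCc3ccccc3)cc2O[C@@H]1c1ccc(OCc2ccccc2)cc1
F0 | step 4 | none | none
F2 | step 10 | 5,7-bis(benzyloxy)-2-[4-(benzyloxy)phenyl]-3-iodo-4H-chromen-4-one | O=c1c(I)c(-c2ccc(OCc3ccccc3)cc2)oc2cc(OCc3ccccc3)cc(OCc3ccccc3)c12
F3 | step 10 | (2R,3R)-5,7-bis(benzyloxy)-2-[4-(benzyloxy)phenyl]-8-bromo-6-(4,4,5,5-tetramethyl-1,3,2-dioxaborolan-2-yl)chroman-3-ol | O[C@@H]1Cc2c(OCc3ccccc3)c(B3OC(C)(C)C(C)(C)O3)c(OCc3ccccc3)c(Br)c2O[C@@H]1c1ccc(OCc2ccccc2)cc1
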